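**Plan**
- Retrosynthesis: the target comes from the silylated furofuran 35 by TES removal, oxidation of the benzylic carbinol to the aryl ketone and desilylation. 35 is cut at C3a–C6a and O2–C3 of the furo[3,4-c]furan to the open-chain iodohydrin allyl ether 33; 33 is cut at the C6–O5 ether bond into cinnamyl bromide 28 and allylic alcohol 14.
- 28 is cut at the aldol bond next to the α-aryl centre and at two aryl–carbon bonds; 14 is cut at the vinyl–carbinol bond and at the C2–C3 bond of the dihydrobenzofuran (carbene C–H insertion).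
- Forward: the cis-dihydrobenzofuran is closed first (step 6), the two halves are joined as an ether (step 21), and both oxolane rings of the 3,7-dioxabicyclo[3.3.0]octane are closed in one pot (step 25).
- Enabling feature: in 33 the iodine-bearing carbon (future C-6a) lies in a 3-oxahex-5-enyl chain C6a–C6–O5–C4–CH=CH2 and is flanked by the benzylic carbinol C-1. 5-exo radical closure gives ring 1 (O5, C4, C3a, C6a, C6) and leaves CH2I four atoms from that hydroxyl, so O-2 can close ring 2 (C1, O2, C3, C3a, C6a).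
- Stereochemistry: C-2/C-3 of the dihydrobenzofuran from a chiral dirhodium carboxylate; C-4 from catalytic asymmetric vinylzinc addition; the α-aryl ketone centre from an Evans aldol; C-1 from CBS reduction; C-3a/C-6a from the cyclization transition state and the cis ring fusion.

Key step: step 25

Assumption: Rh2(R-PTTL)4 is taken to give the (2S,3R)-cis ester 9 in step 6; if the sense of induction is the reverse, the S-ligand catalyst is used instead.

Abbreviations: TIPS = triisopropylsilyl; TES = triethylsilyl; G = 3-methoxy-4-(TIPS-oxy)phenyl; DHB = (2S,3S)-7-methoxy-2-G-3-[(TIPS-oxy)methyl]-2,3-dihydro-1-benzofuran-5-yl; ArA = 3-methoxy-4-(TIPS-oxy)-5-[(1R,2S)-1-G-1-(TES-oxy)-3-(TIPS-oxy)propan-2-yl]phenyl. Furofuran locants: C-1, O-2, C-3, C-3a, C-4, O-5, C-6, C-6a.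

**Shared building blocks**

Step 1
Reactants: 1 vanillin
Product: 2 O-TIPS vanillin
Conditions: i-Pr3SiCl, imidazole, DMF, 25 °C
Reagents that add atoms: triisopropylsilyl chloride, CC(C)[Si](Cl)(C(C)C)C(C)C
Why: Standard phenol silylation; the bulky aryl silyl ether should survive the alkoxide, hydride and radical steps and leave at the end under buffered fluoride.

Step 2
Reactants: 2 O-TIPS vanillin
Product: 3 silyloxybenzyl alcohol
Conditions: NaBH4, MeOH, 0 °C
Reagents that add atoms: none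
Why: Borohydride reduction of an aryl aldehyde to the benzylic alcohol.

Step 3
Reactants: 4 4-bromo-2-methoxyphenol
Product: 5 4-bromo-2-iodo-6-methoxyphenol
Conditions: N-iodosuccinimide, TsOH (cat.), MeCN, 0 → 25 °C
Reagents that add atoms: N-iodosuccinimide, O=C1CCC(=O)N1I
Why: Electrophilic aromatic iodination ortho to the free hydroxyl, the para position being blocked by bromine.

**Fragment B (dihydrobenzofuran allylic alcohol)**

Step 4
Reactants: 5 4-bromo-2-iodo-6-methoxyphenol; 3 silyloxybenzyl alcohol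
Product: 6 aryl benzyl ether
Conditions: PPh3, diisopropyl azodicarboxylate, THF, 0 → 25 °C
Reagents that add atoms: none
Why: Mitsunobu etherification of an acidic phenol with a primary benzylic alcohol.

Step 5
Reactants: 6 aryl benzyl ether; 7 ethyl diazoacetate
Product: 8 aryl diazoacetate
Conditions: Pd(PPh3)4 (5 mol %), Ag2CO3 (0.5 equiv), Et3N (1.3 equiv), toluene, 25 °C
Reagents that add atoms: none
Why: Palladium-catalysed cross-coupling of an aryl iodide with the C–H bond of a diazoacetate (diazo group retained), which at room temperature should leave the aryl bromide untouched.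

Step 6
Reactants: 8 aryl diazoacetate
Product: 9 cis-dihydrobenzofuran ester
Conditions: Rh2(R-PTTL)4 [dirhodium tetrakis(N-phthaloyl-(R)-tert-leucinate)] (1 mol %), toluene, −60 °C
Reagents that add atoms: none
Why: Intramolecular 1,5 C–H insertion of a donor/acceptor rhodium carbene into the benzylic ether C–H bond, a reaction type known to give cis-2-aryl-2,3-dihydrobenzofuran-3-carboxylates, with both new stereocentres fixed by the chiral carboxylate ligands.

Step 7
Reactants: 9 cis-dihydrobenzofuran ester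
Product: 10 primary alcohol
Conditions: i-Bu2AlH, CH2Cl2, −78 → 0 °C
Reagents that add atoms: none
Why: Ester-to-alcohol reduction under non-basic, low-temperature conditions, so the cis α-aryl ester should not epimerize before it is reduced.

Step 8
Reactants: 10 primary alcohol
Product: 11 TIPS ether
Conditions: i-Pr3SiCl, imidazole, DMF, 25 °C
Reagents that add atoms: triisopropylsilyl chloride, CC(C)[Si](Cl)(C(C)C)C(C)C
Why: Routine silylation of a primary alcohol.

Step 9
Reactants: 11 TIPS ether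
Product: 13 dihydrobenzofuran-5-carbaldehyde, via aryllithium 12 (not isolated)
Conditions: n-BuLi, THF, −78 °C; then DMF, −78 → 0 °C; aq. NH4Cl
Reagents that add atoms: N,N-dimethylformamide, CN(C)C=O
Why: Bromine–lithium exchange followed by formylation of the aryllithium with DMF.

Step 10
Reactants: 13 dihydrobenzofuran-5-carbaldehyde
Product: 14 (S)-allylic alcohol
Conditions: Zn(CH=CH2)2 (from CH2=CHMgBr and ZnCl2), (−)-MIB [(2S)-3-exo-morpholinoisoborneol] (10 mol %), toluene, 0 °C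
Reagents that add atoms: divinylzinc, C=C[Zn]C=C
Why: Amino-alcohol-catalysed addition of a vinylzinc reagent to an aryl aldehyde; (−)-MIB directs attack to the Si face and should give the (S)-carbinol under catalyst control, the ring stereocentres being remote.

**Fragment A (cinnamyl bromide with the masked keto side chain)**

Step 11
Reactants: 5 4-bromo-2-iodo-6-methoxyphenol
Product: 15 aryl TIPS ether
Conditions: i-Pr3SiOTf, 2,6-lutidine, CH2Cl2, 0 °C
Reagents that add atoms: triisopropylsilyl trifluoromethanesulfonate, CC(C)[Si](OS(=O)(=O)C(F)(F)F)(C(C)C)C(C)C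
Why: Silyl triflate silylation, needed because the phenol is flanked by two ortho substituents.

Step 12
Reactants: 15 aryl TIPS ether
Product: 16 tert-butyl arylacetate
Conditions: BrZnCH2CO2t-Bu (1.3 equiv), Pd(PPh3)4 (5 mol %), THF, 45 °C
Reagents that add atoms: (2-tert-butoxy-2-oxoethyl)zinc bromide, CC(C)(C)OC(=O)C[Zn]Br
Why: Negishi-type coupling of a Reformatsky reagent at the C–I bond, oxidative addition to C–I being much faster than to C–Br with this catalyst.

Step 13
Reactants: 16 tert-butyl arylacetate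
Product: 17 arylacetic acid
Conditions: CF3CO2H, CH2Cl2, 0 → 25 °C
Reagents that add atoms: none
Why: Acidolysis of a tert-butyl ester, which the aryl silyl ether and aryl bromide should tolerate.

Step 14
Reactants: 17 arylacetic acid; 18 (R)-4-benzyl-2-oxazolidinone
Product: 20 N-arylacetyl imide, via mixed pivalic anhydride 19 (not isolated)
Conditions: t-BuCOCl, Et3N, THF, −20 °C; then 18, LiCl, 25 °C
Reagents that add atoms: none
Why: N-Acylation of the oxazolidinone through the mixed pivalic anhydride, the usual way to load an Evans auxiliary.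

Step 15
Reactants: 20 N-arylacetyl imide; 2 O-TIPS vanillin
Product: 22 syn aldol adduct, via dibutylboron Z-enolate 21 (not isolated)
Conditions: n-Bu2BOTf, i-Pr2NEt, CH2Cl2, −78 → 0 °C; then 2, −78 → 0 °C; H2O2, pH 7 buffer, MeOH work-up
Reagents that add atoms: none
Why: Evans syn aldol: the Z boron enolate reacts through a Zimmerman–Traxler chair on the face away from the auxiliary benzyl group, setting the (2R) α-aryl centre (the 3R carbinol is oxidized later).

Step 16
Reactants: 22 syn aldol adduct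
Product: 23 TES ether
Conditions: Et3SiOTf, 2,6-lutidine, CH2Cl2, −78 °C
Reagents that add atoms: triethylsilyl trifluoromethanesulfonate, CC[Si](CC)(CC)OS(=O)(=O)C(F)(F)F
Why: Silylation of the secondary carbinol with a group that can later be removed selectively in the presence of TIPS ethers, and which blocks retro-aldol.

Step 17
Reactants: 23 TES ether
Product: 24 primary alcohol
Conditions: LiBH4, MeOH (1 equiv), THF, 0 °C
Reagents that add atoms: none
Why: Reductive removal of the oxazolidinone; hydride attack on the imide carbonyl should be faster than enolization, so the α-aryl centre is kept.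

Step 18
Reactants: 24 primary alcohol
Product: 25 bis-TIPS aryl bromide
Conditions: i-Pr3SiCl, imidazole, DMAP (cat.), DMF, 25 °C
Reagents that add atoms: triisopropylsilyl chloride, CC(C)[Si](Cl)(C(C)C)C(C)C
Why: Routine silylation of a primary alcohol under conditions that leave the TES ether in place.

Step 19
Reactants: 25 bis-TIPS aryl bromide; 26 (E)-3-(tributylstannyl)prop-2-en-1-ol
Product: 27 (E)-cinnamyl alcohol
Conditions: Pd(PPh3)4 (5 mol %), toluene, 100 °C
Reagents that add atoms: none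
Why: Stille coupling of an aryl bromide with an alkenylstannane, with retention of the E geometry and tolerance of the free hydroxyl.

Step 20
Reactants: 27 (E)-cinnamyl alcohol
Product: 28 (E)-cinnamyl bromide
Conditions: CBr4, PPh3, 2,6-lutidine, CH2Cl2, −20 °C; used at once
Reagents that add atoms: carbon tetrabromide, BrC(Br)(Br)Br
Why: Appel bromination of a primary allylic alcohol under buffered, near-neutral conditions that the silyl ethers should survive.

**Union and endgame**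

Step 21
Reactants: 14 (S)-allylic alcohol; 28 (E)-cinnamyl bromide
Product: 30 bis-allylic ether, via sodium alkoxide 29 (not isolated)
Conditions: NaH, THF, 0 °C; then 28, Bu4NI (cat.), 0 → 25 °C
Reagents that add atoms: none
Why: Williamson etherification in which the alkoxide attacks the primary allylic bromide (SN2), so the C–O bond at the stereogenic carbinol carbon is never broken and its configuration is kept.

Step 22
Reactants: 30 bis-allylic ether
Product: 31 iodohydrin (diastereomer mixture)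
Conditions: N-iodosuccinimide, NaHCO3, THF/H2O (4:1), 0 °C, dark
Reagents that add atoms: N-iodosuccinimide, O=C1CCC(=O)N1I; water, O
Why: Iodohydroxylation: the electron-rich styrene-type double bond reacts far faster than the terminal vinyl group, and water opens the iodonium ion at the benzylic carbon, placing iodine on the non-benzylic carbon.

Step 23
Reactants: 31 iodohydrin (diastereomer mixture)
Product: 32 α-iodo ketone
Conditions: Dess–Martin periodinane, NaHCO3, CH2Cl2, 0 → 25 °C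
Reagents that add atoms: none
Why: Dess–Martin oxidation of a benzylic alcohol under buffered conditions, which removes the uncontrolled carbinol centre.

Step 24
Reactants: 32 α-iodo ketone
Product: 33 (1R)-iodohydrin
Conditions: (R)-2-methyl-CBS-oxazaborolidine (0.5 equiv), catecholborane, toluene, −78 °C
Reagents that add atoms: none
Why: CBS reduction of an aryl ketone with the aryl group as the large substituent should set the benzylic carbinol under reagent control; the configuration at the iodine-bearing carbon is irrelevant because it becomes a radical.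

Step 25
Reactants: 33 (1R)-iodohydrin
Product: 35 silylated furofuran, via iodomethyl oxolane 34 (not isolated)
Conditions: BEt3 (0.2 equiv, two portions), trace O2 (air), benzene, 25 °C; then THF, KOt-Bu, 0 °C
Reagents that add atoms: none
Why: Ethyl radicals from BEt3 and a trace of O2 abstract iodine from the secondary C–I bond of 33; the radical at the future C-6a is a 3-oxahex-5-enyl radical that adds 5-exo-trig to the internal vinyl carbon (C3a–C6a bond, ring 1), and the primary radical so formed takes iodine from another molecule of 33 to give iodide 34 and carry the chain. Adding KOt-Bu then converts the benzylic hydroxyl at C-1 into its alkoxide, which displaces the primary iodide in a 5-exo-tet Williamson closure (O2–C3 bond, ring 2). The closest known reaction type is the iodine-atom-transfer cyclization of 2-iodoalkyl allyl ethers and iodoacetals (Ueno–Stork-type substrates) to 3-(iodomethyl)oxolanes, followed by base-mediated etherification of an iodo alcohol. C-3a is set in a chair-like transition state with the aryl group on C-4 pseudo-equatorial, so CH2I ends up trans to it; C-6a is set by the preference of a substituted radical carbon to place its substituent cis to the new CH2 group, and only that cis isomer can reach the cis-fused bicycle. C-1 and C-4 are not touched (no bond to either is broken), so both aryl groups come out exo. The step needs 5-exo over 6-endo closure (secured by the unsubstituted vinyl terminus), cyclization before any epoxide formation (secured by adding base only after 33 is consumed) and cis over trans at the ring fusion (the trans iodide stays open and is removed).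

Step 26
Reactants: 35 silylated furofuran
Product: 36 benzylic alcohol
Conditions: pyridinium p-toluenesulfonate (0.2 equiv), MeOH/CH2Cl2 (1:1), 0 → 25 °C
Reagents that add atoms: none
Why: Mild acid-catalysed methanolysis cleaves the secondary TES ether much faster than the primary and aryl TIPS ethers and should not ionize the benzylic ring ethers.

Step 27
Reactants: 36 benzylic alcohol
Product: 37 aryl ketone
Conditions: Dess–Martin periodinane, NaHCO3, CH2Cl2, 0 °C
Reagents that add atoms: none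
Why: Dess–Martin oxidation of the only free hydroxyl under neutral conditions, under which the new α-aryl ketone stereocentre should not enolize.

Step 28
Reactants: 37 aryl ketone
Product: 38 target
Conditions: Bu4NF/AcOH (1:1, excess), THF, 0 → 25 °C
Reagents that add atoms: none
Why: Acetic-acid-buffered fluoride should remove the three aryl and two primary TIPS groups without base-induced epimerization or retro-aldol of the α-aryl β-hydroxy ketone.

**Compound list**

1 | vanillin (4-hydroxy-3-methoxybenzaldehyde) | COc1cc(C=O)ccc1O | starting material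
2 | 3-methoxy-4-(TIPS-oxy)benzaldehyde | COc1cc(C=O)ccc1O[Si](C(C)C)(C(C)C)C(C)C | intermediate
3 | [3-methoxy-4-(TIPS-oxy)phenyl]methanol | COc1cc(CO)ccc1O[Si](C(C)C)(C(C)C)C(C)C | intermediate
4 | 4-bromo-2-methoxyphenol | COc1cc(Br)ccc1O | starting material
5 | 4-bromo-2-iodo-6-methoxyphenol | COc1cc(Br)cc(I)c1O | intermediate
6 | 5-bromo-1-iodo-3-methoxy-2-(G-methoxy)benzene | COc1cc(Br)cc(I)c1OCc1ccc(O[Si](C(C)C)(C(C)C)C(C)C)c(OC)c1 | intermediate
7 | ethyl diazoacetate | CCOC(=O)C=[N+]=[N-] | starting material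
8 | ethyl 2-[5-bromo-3-methoxy-2-(G-methoxy)phenyl]-2-diazoacetate | CCOC(=O)C(=[N+]=[N-])c1cc(Br)cc(OC)c1OCc1ccc(O[Si](C(C)C)(C(C)C)C(C)C)c(OC)c1 | intermediate
9 | ethyl (2S,3R)-5-bromo-7-methoxy-2-G-2,3-dihydro-1-benzofuran-3-carboxylate (2,3-cis) | Brc1cc(OC)c2c(c1)[C@@H](C(=O)OCC)[C@@H](c1ccc(O[Si](C(C)C)(C(C)C)C(C)C)c(OC)c1)O2 | intermediate
10 | [(2S,3S)-5-bromo-7-methoxy-2-G-2,3-dihydro-1-benzofuran-3-yl]methanol (cis) | Brc1cc(OC)c2c(c1)[C@@H](CO)[C@@H](c1ccc(O[Si](C(C)C)(C(C)C)C(C)C)c(OC)c1)O2 | intermediate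
11 | (2S,3S)-5-bromo-7-methoxy-2-G-3-[(TIPS-oxy)methyl]-2,3-dihydro-1-benzofuran | Brc1cc(OC)c2c(c1)[C@@H](CO[Si](C(C)C)(C(C)C)C(C)C)[C@@H](c1ccc(O[Si](C(C)C)(C(C)C)C(C)C)c(OC)c1)O2 | intermediate
12 | 5-lithio analogue of 11 (aryllithium) | [Li]c1cc(OC)c2c(c1)[C@@H](CO[Si](C(C)C)(C(C)C)C(C)C)[C@@H](c1ccc(O[Si](C(C)C)(C(C)C)C(C)C)c(OC)c1)O2 | intermediate (not isolated)
13 | (2S,3S)-7-methoxy-2-G-3-[(TIPS-oxy)methyl]-2,3-dihydro-1-benzofuran-5-carbaldehyde | O=Cc1cc(OC)c2c(c1)[C@@H](CO[Si](C(C)C)(C(C)C)C(C)C)[C@@H](c1ccc(O[Si](C(C)C)(C(C)C)C(C)C)c(OC)c1)O2 | intermediate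
14 | (1S)-1-DHB-prop-2-en-1-ol | O[C@@H](C=C)c1cc(OC)c2c(c1)[C@@H](CO[Si](C(C)C)(C(C)C)C(C)C)[C@@H](c1ccc(O[Si](C(C)C)(C(C)C)C(C)C)c(OC)c1)O2 | intermediate
15 | (4-bromo-2-iodo-6-methoxyphenoxy)triisopropylsilane | COc1cc(Br)cc(I)c1O[Si](C(C)C)(C(C)C)C(C)C | intermediate
16 | tert-butyl 2-[5-bromo-3-methoxy-2-(TIPS-oxy)phenyl]acetate | COc1cc(Br)cc(CC(=O)OC(C)(C)C)c1O[Si](C(C)C)(C(C)C)C(C)C | intermediate
17 | 2-[5-bromo-3-methoxy-2-(TIPS-oxy)phenyl]acetic acid | COc1cc(Br)cc(CC(=O)O)c1O[Si](C(C)C)(C(C)C)C(C)C | intermediate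
18 | (4R)-4-benzyl-1,3-oxazolidin-2-one | O=C1N[C@H](Cc2ccccc2)CO1 | starting material
19 | mixed anhydride of 17 with pivalic acid | COc1cc(Br)cc(CC(=O)OC(=O)C(C)(C)C)c1O[Si](C(C)C)(C(C)C)C(C)C | intermediate (not isolated)
20 | (4R)-4-benzyl-3-{2-[5-bromo-3-methoxy-2-(TIPS-oxy)phenyl]acetyl}-1,3-oxazolidin-2-one | COc1cc(Br)cc(CC(=O)N2C(=O)OC[C@H]2Cc2ccccc2)c1O[Si](C(C)C)(C(C)C)C(C)C | intermediate
21 | (Z)-dibutylboron enolate of 20 | COc1cc(Br)cc(/C=C(\OB(CCCC)CCCC)N2C(=O)OC[C@H]2Cc2ccccc2)c1O[Si](C(C)C)(C(C)C)C(C)C | intermediate (not isolated)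
22 | (4R)-4-benzyl-3-{(2R,3R)-2-[5-bromo-3-methoxy-2-(TIPS-oxy)phenyl]-3-G-3-hydroxypropanoyl}-1,3-oxazolidin-2-one | COc1cc([C@H](O)[C@H](C(=O)N3C(=O)OC[C@H]3Cc3ccccc3)c2cc(Br)cc(OC)c2O[Si](C(C)C)(C(C)C)C(C)C)ccc1O[Si](C(C)C)(C(C)C)C(C)C | intermediate
23 | 3-O-TES ether of 22 | COc1cc([C@H](O[Si](CC)(CC)CC)[C@H](C(=O)N3C(=O)OC[C@H]3Cc3ccccc3)c2cc(Br)cc(OC)c2O[Si](C(C)C)(C(C)C)C(C)C)ccc1O[Si](C(C)C)(C(C)C)C(C)C | intermediate
24 | (2S,3R)-2-[5-bromo-3-methoxy-2-(TIPS-oxy)phenyl]-3-G-3-(TES-oxy)propan-1-ol | COc1cc([C@H](O[Si](CC)(CC)CC)[C@H](CO)c2cc(Br)cc(OC)c2O[Si](C(C)C)(C(C)C)C(C)C)ccc1O[Si](C(C)C)(C(C)C)C(C)C | intermediate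
25 | 5-bromo-3-methoxy-2-(TIPS-oxy)-1-[(1R,2S)-1-G-1-(TES-oxy)-3-(TIPS-oxy)propan-2-yl]benzene | COc1cc([C@H](O[Si](CC)(CC)CC)[C@H](CO[Si](C(C)C)(C(C)C)C(C)C)c2cc(Br)cc(OC)c2O[Si](C(C)C)(C(C)C)C(C)C)ccc1O[Si](C(C)C)(C(C)C)C(C)C | intermediate
26 | (E)-3-(tributylstannyl)prop-2-en-1-ol | OC/C=C/[Sn](CCCC)(CCCC)CCCC | starting material
27 | (E)-3-ArA-prop-2-en-1-ol | COc1cc([C@H](O[Si](CC)(CC)CC)[C@H](CO[Si](C(C)C)(C(C)C)C(C)C)c2cc(/C=C/CO)cc(OC)c2O[Si](C(C)C)(C(C)C)C(C)C)ccc1O[Si](C(C)C)(C(C)C)C(C)C | intermediate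
28 | (E)-3-ArA-prop-2-en-1-yl bromide | COc1cc([C@H](O[Si](CC)(CC)CC)[C@H](CO[Si](C(C)C)(C(C)C)C(C)C)c2cc(/C=C/CBr)cc(OC)c2O[Si](C(C)C)(C(C)C)C(C)C)ccc1O[Si](C(C)C)(C(C)C)C(C)C | intermediate
29 | sodium (1S)-1-DHB-prop-2-en-1-olate | [Na+].[O-][C@@H](C=C)c1cc(OC)c2c(c1)[C@@H](CO[Si](C(C)C)(C(C)C)C(C)C)[C@@H](c1ccc(O[Si](C(C)C)(C(C)C)C(C)C)c(OC)c1)O2 | intermediate (not isolated)
30 | (E)-3-ArA-prop-2-en-1-yl (1S)-1-DHB-prop-2-en-1-yl ether | COc1cc([C@H](O[Si](CC)(CC)CC)[C@H](CO[Si](C(C)C)(C(C)C)C(C)C)c2cc(/C=C/CO[C@@H](C=C)c3cc(OC)c4c(c3)[C@@H](CO[Si](C(C)C)(C(C)C)C(C)C)[C@@H](c3ccc(O[Si](C(C)C)(C(C)C)C(C)C)c(OC)c3)O4)cc(OC)c2O[Si](C(C)C)(C(C)C)C(C)C)ccc1O[Si](C(C)C)(C(C)C)C(C)C | intermediate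
31 | 1-ArA-2-iodo-3-{[(1S)-1-DHB-prop-2-en-1-yl]oxy}propan-1-ol, mixture of diastereomers at C-1 and C-2 | COc1cc([C@H](O[Si](CC)(CC)CC)[C@H](CO[Si](C(C)C)(C(C)C)C(C)C)c2cc(C(O)C(I)CO[C@@H](C=C)c3cc(OC)c4c(c3)[C@@H](CO[Si](C(C)C)(C(C)C)C(C)C)[C@@H](c3ccc(O[Si](C(C)C)(C(C)C)C(C)C)c(OC)c3)O4)cc(OC)c2O[Si](C(C)C)(C(C)C)C(C)C)ccc1O[Si](C(C)C)(C(C)C)C(C)C | intermediate
32 | 1-ArA-2-iodo-3-{[(1S)-1-DHB-prop-2-en-1-yl]oxy}propan-1-one, both C-2 epimers | COc1cc([C@H](O[Si](CC)(CC)CC)[C@H](CO[Si](C(C)C)(C(C)C)C(C)C)c2cc(C(=O)C(I)CO[C@@H](C=C)c3cc(OC)c4c(c3)[C@@H](CO[Si](C(C)C)(C(C)C)C(C)C)[C@@H](c3ccc(O[Si](C(C)C)(C(C)C)C(C)C)c(OC)c3)O4)cc(OC)c2O[Si](C(C)C)(C(C)C)C(C)C)ccc1O[Si](C(C)C)(C(C)C)C(C)C | intermediate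
33 | (1R)-1-ArA-2-iodo-3-{[(1S)-1-DHB-prop-2-en-1-yl]oxy}propan-1-ol, both C-2 epimers | COc1cc([C@H](O[Si](CC)(CC)CC)[C@H](CO[Si](C(C)C)(C(C)C)C(C)C)c2cc([C@@H](O)C(I)CO[C@@H](C=C)c3cc(OC)c4c(c3)[C@@H](CO[Si](C(C)C)(C(C)C)C(C)C)[C@@H](c3ccc(O[Si](C(C)C)(C(C)C)C(C)C)c(OC)c3)O4)cc(OC)c2O[Si](C(C)C)(C(C)C)C(C)C)ccc1O[Si](C(C)C)(C(C)C)C(C)C | intermediate
34 | (S)-ArA[(3R,4S,5S)-5-DHB-4-(iodomethyl)oxolan-3-yl]methanol | COc1cc([C@H](O[Si](CC)(CC)CC)[C@H](CO[Si](C(C)C)(C(C)C)C(C)C)c2cc([C@@H](O)[C@H]5CO[C@H](c3cc(OC)c4c(c3)[C@@H](CO[Si](C(C)C)(C(C)C)C(C)C)[C@@H](c3ccc(O[Si](C(C)C)(C(C)C)C(C)C)c(OC)c3)O4)[C@H]5CI)cc(OC)c2O[Si](C(C)C)(C(C)C)C(C)C)ccc1O[Si](C(C)C)(C(C)C)C(C)C | intermediate (not isolated)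
35 | (1S,3aR,4S,6aR)-1-ArA-4-DHB-tetrahydro-1H,3H-furo[3,4-c]furan | COc1cc([C@H](O[Si](CC)(CC)CC)[C@H](CO[Si](C(C)C)(C(C)C)C(C)C)c2cc([C@H]3OC[C@H]4[C@@H]3CO[C@@H]4c3cc(OC)c4c(c3)[C@@H](CO[Si](C(C)C)(C(C)C)C(C)C)[C@@H](c3ccc(O[Si](C(C)C)(C(C)C)C(C)C)c(OC)c3)O4)cc(OC)c2O[Si](C(C)C)(C(C)C)C(C)C)ccc1O[Si](C(C)C)(C(C)C)C(C)C | intermediate
36 | 35 without its TES group: (1R,2S)-1-G-2-{3-methoxy-2-(TIPS-oxy)-5-[(1S,3aR,4S,6aR)-4-DHB-tetrahydro-1H,3H-furo[3,4-c]furan-1-yl]phenyl}-3-(TIPS-oxy)propan-1-ol | COc1cc([C@H](O)[C@H](CO[Si](C(C)C)(C(C)C)C(C)C)c2cc([C@H]3OC[C@H]4[C@@H]3CO[C@@H]4c3cc(OC)c4c(c3)[C@@H](CO[Si](C(C)C)(C(C)C)C(C)C)[C@@H](c3ccc(O[Si](C(C)C)(C(C)C)C(C)C)c(OC)c3)O4)cc(OC)c2O[Si](C(C)C)(C(C)C)C(C)C)ccc1O[Si](C(C)C)(C(C)C)C(C)C | intermediate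
37 | (2S)-1-G-2-{3-methoxy-2-(TIPS-oxy)-5-[(1S,3aR,4S,6aR)-4-DHB-tetrahydro-1H,3H-furo[3,4-c]furan-1-yl]phenyl}-3-(TIPS-oxy)propan-1-one | COc1cc(C(=O)[C@H](CO[Si](C(C)C)(C(C)C)C(C)C)c2cc([C@H]3OC[C@H]4[C@@H]3CO[C@@H]4c3cc(OC)c4c(c3)[C@@H](CO[Si](C(C)C)(C(C)C)C(C)C)[C@@H](c3ccc(O[Si](C(C)C)(C(C)C)C(C)C)c(OC)c3)O4)cc(OC)c2O[Si](C(C)C)(C(C)C)C(C)C)ccc1O[Si](C(C)C)(C(C)C)C(C)C | intermediate
38 | (2S)-3-hydroxy-1-(4-hydroxy-3-methoxyphenyl)-2-{2-hydroxy-5-[(1S,3aR,4S,6aR)-4-{(2S,3S)-2-(4-hydroxy-3-methoxyphenyl)-3-(hydroxymethyl)-7-methoxy-2,3-dihydro-1-benzofuran-5-yl}tetrahydro-1H,3H-furo[3,4-c]furan-1-yl]-3-methoxyphenyl}propan-1-one | COc1cc(C(=O)[C@H](CO)c2cc([C@H]3OC[C@H]4[C@@H]3CO[C@@H]4c3cc(OC)c4c(c3)[C@@H](CO)[C@@H](c3ccc(O)c(OC)c3)O4)cc(OC)c2O)ccc1O | target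

**Count and risks**

Total step count: 28. Longest linear sequence: 19 steps (4 → 5 → 15 → 16 → 17 → 20 → 22 → 23 → 24 → 25 → 27 → 28 → 30 → 31 → 32 → 33 → 35 → 36 → 37 → 38; steps 3, 11 to 28).

Step 25 (key step). What may go wrong: short radical chains in the iodine transfer from an unactivated secondary iodide, poor cis/trans selectivity at the ring fusion, or epoxide closure of unreacted iodohydrin when base is added. The fallback sets out from 33 and comes back at 35. Slow addition of Bu3SnH to 33 in toluene under dry air at 0 °C, followed by PPh3 to reduce the hydroperoxide (a known oxygen-trapping radical cyclization), should give the hydroxymethyl oxolane, diol F1. Selective sulfonylation of its primary hydroxyl (TsCl, Et3N, DMAP, CH2Cl2, 0 °C) should give the monotosylate F2, and NaH in THF should then close the second ring to 35.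

Step 24. What may go wrong: loss of reagent control at the carbonyl, because the adjacent iodine-bearing stereocentre makes one epimer of 32 a mismatched case; reductive loss of iodine or elimination of the β-alkoxy group. The fallback sets out from 31 and comes back at 35. Steps 23 and 24 are dropped, the mixture 31 is taken through the conditions of step 25, and 35 is separated by chromatography from its C-1 epimer, the endo-aryl furofuran F3. In the rigid bicycle the two differ as exo and endo isomers and should separate far more easily than the open-chain epimers; half of the material is lost.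

Step 15. What may go wrong: slow enolization and aldol addition next to the bulky ortho silyloxy group, with epimerization of the α-aryl centre or retro-aldol on work-up. The fallback sets out from 15 and comes back at 24, bypassing steps 12 to 17. Coupling of 15 with 7 under the conditions of step 5 should give the aryl diazoacetate F4. Silylation of 3 (Et3SiCl, imidazole, DMF) gives the benzyl triethylsilyl ether F5. Intermolecular insertion of the rhodium carbene from F4 into the benzylic C–H bond of F5 (F5 in excess, CH2Cl2, −40 °C, with whichever antipode of Rh2(PTTL)4 gives the 2R ester) is a known route to syn aldol-type products and should give the β-silyloxy ester F6. Reduction with i-Bu2AlH then gives 24.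

Further compounds
F1 | step 25 | (S)-ArA[(3R,4R,5S)-5-DHB-4-(hydroxymethyl)oxolan-3-yl]methanol | COc1cc([C@H](O[Si](CC)(CC)CC)[C@H](CO[Si](C(C)C)(C(C)C)C(C)C)c2cc([C@@H](O)[C@H]5CO[C@H](c3cc(OC)c4c(c3)[C@@H](CO[Si](C(C)C)(C(C)C)C(C)C)[C@@H](c3ccc(O[Si](C(C)C)(C(C)C)C(C)C)c(OC)c3)O4)[C@H]5CO)cc(OC)c2O[Si](C(C)C)(C(C)C)C(C)C)ccc1O[Si](C(C)C)(C(C)C)C(C)C
F2 | step 25 | primary 4-methylbenzenesulfonate of F1 | COc1cc([C@H](O[Si](CC)(CC)CC)[C@H](CO[Si](C(C)C)(C(C)C)C(C)C)c2cc([C@@H](O)[C@H]5CO[C@H](c3cc(OC)c4c(c3)[C@@H](CO[Si](C(C)C)(C(C)C)C(C)C)[C@@H](c3ccc(O[Si](C(C)C)(C(C)C)C(C)C)c(OC)c3)O4)[C@H]5COS(=O)(=O)c6ccc(C)cc6)cc(OC)c2O[Si](C(C)C)(C(C)C)C(C)C)ccc1O[Si](C(C)C)(C(C)C)C(C)C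
F3 | step 24 | (1R,3aR,4S,6aR)-1-ArA-4-DHB-tetrahydro-1H,3H-furo[3,4-c]furan (C-1 epimer of 35) | COc1cc([C@H](O[Si](CC)(CC)CC)[C@H](CO[Si](C(C)C)(C(C)C)C(C)C)c2cc([C@@H]3OC[C@H]4[C@@H]3CO[C@@H]4c3cc(OC)c4c(c3)[C@@H](CO[Si](C(C)C)(C(C)C)C(C)C)[C@@H](c3ccc(O[Si](C(C)C)(C(C)C)C(C)C)c(OC)c3)O4)cc(OC)c2O[Si](C(C)C)(C(C)C)C(C)C)ccc1O[Si](C(C)C)(C(C)C)C(C)C
F4 | step 15 | ethyl 2-[5-bromo-3-methoxy-2-(TIPS-oxy)phenyl]-2-diazoacetate | CCOC(=O)C(=[N+]=[N-])c1cc(Br)cc(OC)c1O[Si](C(C)C)(C(C)C)C(C)C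
F5 | step 15 | triethyl{[3-methoxy-4-(TIPS-oxy)benzyl]oxy}silane | COc1cc(CO[Si](CC)(CC)CC)ccc1O[Si](C(C)C)(C(C)C)C(C)C
F6 | step 15 | ethyl (2R,3R)-2-[5-bromo-3-methoxy-2-(TIPS-oxy)phenyl]-3-G-3-(TES-oxy)propanoate | COc1cc([C@H](O[Si](CC)(CC)CC)[C@H](C(=O)OCC)c2cc(Br)cc(OC)c2O[Si](C(C)C)(C(C)C)C(C)C)ccc1O[Si](C(C)C)(C(C)C)C(C)C
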